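Don't read a falling X as X decaying. At 25.0 h, teal, green and violet stand at 46.5%, 46.8% and 46.1%, though Q runs from 0.029 mol% to 0.12 mol%. So the slow fall does not follow Q.

| setting | teal | green | violet | grey | theta | zeta | beta | gamma |
|---|---|---|---|---|---|---|---|---|
| G | 0.020 M | 0.020 M | 0.020 M | 0.040 M | 0.020 M (fed, over 50.0 h) | 0.020 M | 0.020 M | 0.020 M |
| Z | 1.2 equiv | 1.2 equiv | 1.2 equiv | 1.2 equiv | 1.20 equiv | 1.20 equiv | 1.20 equiv | 1.20 equiv (fed, over 50.0 h) |
| Q | 0.059 mol% | 0.029 mol% | 0.12 mol% | 0.059 mol% | 0.059 mol% | 0.059 mol% | 0.059 mol% | 0.059 mol% |
| remark | run made earlier | run made earlier | run made earlier | run made earlier | all but G at the start; G goes in evenly over 50.0 h, the run ends at 50 h | everything together in a closed stirred flask, run for 50 h | one stirred flow tank at steady state, fed with the mixture as stated, mean residence time 50 h | a stirred flask in which Z is dosed at a steady rate over 50.0 h without added volume, worked up at 50 h |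
| time |  |  |  |  | 50 h | 50 h |  | 50 h |

| run | time / h | X / % |
|---|---|---|
| teal | 6.00 | 58.6 |
| teal | 12.0 | 54.6 |
| teal | 20.0 | 49.0 |
| teal | 25.0 | 46.5 |
| teal | 30.0 | 44.1 |
| green | 4.00 | 59.8 |
| green | 12.0 | 54.3 |
| green | 25.0 | 46.8 |
| green | 40.0 | 39.1 |
| green | 48.0 | 36.0 |
| violet | 4.00 | 59.2 |
| violet | 12.0 | 54.5 |
| violet | 25.0 | 46.1 |
| violet | 40.0 | 38.8 |
| violet | 48.0 | 34.3 |
| grey | 10.0 | 66.9 |
| grey | 20.0 | 62.5 |
| grey | 30.0 | 57.1 |
| grey | 40.0 | 51.8 |
| grey | 48.0 | 48.0 |

(standard deviation of a reading: 0.5 percentage points)

* the set-up with the highest amount of X at the outlet or at the end, in percent of the G put in ("none" if the first two lie within 2 percentage points) (theta / zeta / beta / gamma / none)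
* amount of X at the outlet or at the end, in percent of the G put in, theta
* amount of X at the outlet or at the end, in percent of the G put in, zeta
* amount of X at the outlet or at the end, in percent of the G put in, beta
* amount of X at the outlet or at the end, in percent of the G put in, gamma

- the stated concentrations are those of everything mixed, before any reaction; amounts are the same in each set-up
- the feed brings no volume worth counting
- the earlier runs were made in a closed, stirred flask

Treat the binding as a fast pre-equilibrium. Work in fractions of the G charge: x for X, z for free Z. Teal's first two readings run back to 62.6% at the start, so the binding number b, x over unbound G over z, reads 2.92. Each reading now gives z, and x plus z is the Z still alive. Call the hourly loss of that Z per unit of free Z the drain constant: teal reads 0.0397 /h. Grey, with b at 5.83, reads 0.0393 /h. Charged to free G instead, the two runs read 0.0432 /h and 0.0463 /h, further apart. So I put a first-order loss on free Z, with bound Z shielded. Bare Z halves in 17.5 h and keeps 13.8% over the run.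

Theta and gamma, the dosed flasks, then need the binding plus one line: z equals A minus Bx. A is the free Z with nothing bound; B is the survival of Z from the moment X took it to the end.

Draw theta: X starts at 77.8% of the feed, bends near one half-life of Z, then flattens. Count its X as bound at a quarter of the run: I get 24.3%. Gamma has no knee: X climbs to the end. Count its X as bound at half of the run: I get 49.6%. The tank balance gives beta 43.0%. Green's last readings run on to 35.2% for zeta. I pick gamma.

The forecast differs: it picks theta, with theta 48.9%, zeta 34.5%, beta 41.3% and gamma 22%, arguing that “free G stays low under excess Z”.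

The flasks give gamma as best, with theta 24.7%, zeta 34.9%, beta 41.8% and gamma 49.4%.

    Z → D (k = 6.53 × 10⁻⁴ /min)
    G + Z → L (k = 0.00146 /M/min)
    G + Z + Q ⇌ X + Q, rate k3*[G]*[Z]*[Q] forward; the back reaction follows from the equilibrium constant (K = 145 /M, k = 1.48 × 10⁵ /M²/min)

In theta at 11.9 h, the half-life of G by the forward step to X alone is 0.52 h, far shorter than the 18 h half-life of Z by the path to D. Theta ends with 9.4% of its Z free, where the drain constant leaves bare Z 13.8%. For the neighbour theta flask at 0.0050 M of G, scaling b by its G gives 9.48%, and that flask holds 10.2%.

The readings were computed for substances that don't exist, noise included.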